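## Analysis of the target

Stenosporic acid (17) is a para-depside: two benzene rings and no other ring, joined by an aryl ester between the carboxyl carbon of ring A and the oxygen on C4 of ring B. Ring A is a 2-hydroxy-4-methoxy-6-propylbenzoyl unit; ring B is a benzoic acid with a hydroxyl on C2, the ester oxygen on C4 and a pentyl chain on C6. There is no stereocenter, so every selectivity question is one of position: which ring A oxygen carries the methyl group, which ring B oxygen carries the acyl group, and where the carboxyl sits relative to the alkyl chain. The sensitive points are the aryl ester, an activated ester that bases, fluoride and alcohols can cleave or exchange, and the free 2-hydroxybenzoic acid of ring B, which decarboxylates on heating or in strong acid. The difficulty lies in delivering a hindered, doubly ortho-substituted aroyl group to exactly one of two resorcinol-type oxygens of ring B, and in freeing three acidic groups at the end without touching the ester. The strategy rests on the fact that C2, C3, C4 and C5 of ring B, with their oxygens on C2 and C4, are the diene unit of an enol derivative of a cyclohexane-1,3-dione, while C1 (carboxyl) and C6 (pentyl) are the two acetylenic carbons of an oct-2-ynoate. At the diene stage O4 is an enolate oxygen and the only free oxygen in the molecule, so it can take the ring A acyl group before ring B exists.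

## Retrosynthetic reasoning

**Protecting groups (17 from 16).** The last operation cuts three O–CH2Ph bonds: the ring A ether on O2, the ring B ether on O2 and the carboxyl ester. One neutral hydrogenolysis then gives 17 with no base, acid or heat near the depside ester or the salicylic acid. A silyl ether on O2 of ring B would serve the cycloaddition equally well. It would, however, need a separate fluoride step in the presence of the aryl ester and would put a bulkier group on a bond-forming diene terminus, so that oxygen is carried as a benzyl ether.

**Ring B (16 from 11 and 14).** The bonds C1–C2 and C5–C6 of ring B are cut and a CH2–C(CH3)2 bridge is added back across C2 and C5. This divides ring B into a four-carbon diene that carries both oxygens (dienyl ester 11) and a two-carbon unit that carries carboxyl and pentyl (benzyl oct-2-ynoate 14). No other pair of bonds separates the oxygenated half from the carbon-substituted half so cleanly. The cut also removes the need to acylate one hydroxyl of a resorcylate in the presence of the other. The forward reaction has to add the diene to the alkyne with the benzyloxy-bearing terminus on the ester-bearing carbon, and then expel the saturated bridge as an alkene to aromatize.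

**Enol ester (11 from 9 and 7).** The O–C(acyl) bond of the dienyl ester is cut, giving the lithium dienolate 10 of vinylogous ester 9 and acid chloride 7. The order of events fixes the constitution of the diene. Enol ether first, then kinetic deprotonation of 9 at the CH2 between the carbonyl and the quaternary carbon, puts the new acyloxy group on an internal diene carbon and leaves the benzyloxy group on a terminus. Compound 11 is therefore the cyclohexa-1,5-dien-1-yl ester. The isomeric 1,3-dien-1-yl ester, which the reverse order would give, has the acyloxy group on a terminus and would deliver the depside oxygen ortho to the carboxyl. The forward reaction has to acylate 10 on oxygen and not on carbon.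

**Vinylogous ester (9 from 8).** The enol ether O–CH2Ph bond is cut back to dimedone (8). The two carbonyls of 8 are equivalent, so mono-etherification poses no regiochemical question, and 9 is a stable compound.

**Ynoate (14 from 12).** The bond between the alkyne carbon and the carbonyl carbon is cut, leading to hept-1-yne (12) through its lithium acetylide 13 and a chloroformate. This is one step and brings in the benzyl ester that the final hydrogenolysis removes.

**Ring A acyl donor (7 from 1).** Acid chloride 7 goes back to acid 6 and aldehyde 5. The benzyl group on O2 (5 from 4) and the methyl group on O4 (4 from 3) are then removed in turn, and the aryl–CHO bond of 3 is cut to reach 5-propylresorcinol (1). A formyl group is used as the latent carboxyl because its hydrogen bond to the ortho hydroxyl tells the two hydroxyls of 3 apart for methylation. It also passes through both alkylations and is oxidized at the end, so no hindered ester has to be hydrolysed.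

## Alternatives that were turned down

**Alternative 1: biomimetic aldol closure of ring A on a triketo aryl ester.**
- Disconnection: the C1–C6 bond of ring A, leaving the open-chain ester A2 (benzyl 2-hydroxy-6-pentyl-4-[(3,5,7-trioxodecanoyl)oxy]benzoate) already attached to O4 of ring B.
- Forward key step: base folds A2 by aldol attack of its C2 methylene on the C7 ketone, and dehydration gives A1 (benzyl 4-[(2,4-dihydroxy-6-propylbenzoyl)oxy]-2-hydroxy-6-pentylbenzoate).
- For it: it follows polyketide logic, ring A needs no protecting group, and the ester is formed with an unhindered aliphatic acyl group. On that last point it is stronger than the chosen route, which must transfer a 2,6-disubstituted aroyl group.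
- Against it: A2 is an aryl ester of a β-keto acid, so the depside bond is itself a good leaving group. Under the base needed for the aldol, the C6 methylene can attack the ester carbonyl in a Claisen mode, or an enol oxygen can lactonize to a pyrone. Both paths release the ring B phenoxide. A1 also has two free hydroxyls on ring A and must be methylated on O4 only, on the most fragile intermediate. Ring B with a free O4 and the tetraketide chain must each be made first.
- Comparison: the chosen route closes its ring under neutral heat with the ester as a spectator and carries the methyl ether from the first aromatic intermediate.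

**Alternative 2: pyrone cycloaddition with loss of the lactone bridge to build ring B.**
- Disconnection: C2–C3 and C1–C6 of ring B, giving pyrone A4 (2-oxo-6-pentyl-2H-pyran-4-yl 2,4-dimethoxy-6-propylbenzoate) and alkoxy ynoate A5 (benzyl 3-methoxyprop-2-ynoate).
- Forward key step: A5 adds across C3 and C6 of A4, and cycloreversion of the bridged lactone gives A3 (benzyl 4-[(2,4-dimethoxy-6-propylbenzoyl)oxy]-2-methoxy-6-pentylbenzoate).
- For it: like the chosen strategy it acylates an enol-type oxygen instead of a resorcinol. A4 is sturdier to handle than a dienol ether, which is a point in its favour. Polarity places the nucleophilic C3 of the pyrone on the methoxy-bearing alkyne carbon, and the aromatization is irreversible.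
- Against it: 2-pyrones are electron-poor, reluctant dienes. A5 is a push–pull alkoxyalkyne that is hard to prepare and store, and its donor group lowers its dienophilicity, so the two partners are poorly matched. A3 carries three methyl ethers, and the two ortho to carbonyl groups must be cleaved with a Lewis acid on the depside while the ring A 4-methoxy group stays.
- Comparison: the chosen route pairs an electron-rich diene with a stable, ordinary ynoate and ends in a neutral hydrogenolysis.

**Alternative 3: oxygenated diene plus aryl ynoate to build ring A.**
- Disconnection: C1–C2 and C5–C6 of ring A, giving aryl ynoate A7 (benzyl 4-(hex-2-ynoyloxy)-2-hydroxy-6-pentylbenzoate) and diene A8 ([(1,3-dimethoxybuta-1,3-dien-1-yl)oxy]trimethylsilane).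
- Forward key step: A8 adds across the triple bond of A7, 1,4-elimination of the acetal methoxy group aromatizes the ring, and work-up frees the 2-hydroxyl to give A6 (benzyl 2-hydroxy-4-[(2-hydroxy-4-methoxy-6-propylbenzoyl)oxy]-6-pentylbenzoate).
- For it: A8 is far more electron-rich than diene 11 and A7 is more electron-poor than ynoate 14, so this cycloaddition should run at lower temperature. The ring A pattern arises without protecting groups, and A6 is one hydrogenolysis from the target. On cycloaddition reactivity and on protecting-group economy it is stronger than the chosen route.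
- Against it: the group that activates the dienophile is the depside carbonyl itself, an aryl ester facing a silyl ketene acetal. Acyl transfer to A8 with loss of the ring B phenoxide, and conjugate addition, compete with cycloaddition. Ring B must be made separately as a 2,4-dihydroxy-6-pentylbenzoate and then acylated on O4 and not on O2 with a reactive ynoyl donor.
- Comparison: the chosen route keeps the depside carbonyl as a hindered spectator, never has to tell the ring B hydroxyls apart, and makes ring A by ordinary aromatic chemistry.

Key step: step 9

## Route

Assumption: 5-propylresorcinol (1) is treated as a purchasable compound.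

Step 1
Reactants: 1 5-propylbenzene-1,3-diol (divarinol)
Product: 3 2,4-dihydroxy-6-propylbenzaldehyde, via aryl iminium chloride 2 (not isolated)
Conditions: POCl3 (1.2 equiv), DMF, 0 °C to rt; then H2O, 50 °C
Reagents that add atoms: N,N-dimethylformamide, CN(C)C=O; water, O
Why: Vilsmeier–Haack formylation; the chloroiminium ion should attack C4 of the resorcinol (para to one hydroxyl, ortho to the other) in preference to the more crowded C2 between both hydroxyls, and hydrolysis of iminium salt 2 frees the aldehyde.

Step 2
Reactants: 3 2,4-dihydroxy-6-propylbenzaldehyde
Product: 4 2-hydroxy-4-methoxy-6-propylbenzaldehyde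
Conditions: MeI (1.1 equiv), K2CO3 (1.0 equiv), acetone, rt
Reagents that add atoms: iodomethane, CI
Why: Williamson ether synthesis; the 2-hydroxyl is tied up in a hydrogen bond to the formyl oxygen and is less acidic and less nucleophilic, so limited base and iodomethane should take the 4-hydroxyl only.

Step 3
Reactants: 4 2-hydroxy-4-methoxy-6-propylbenzaldehyde
Product: 5 2-(benzyloxy)-4-methoxy-6-propylbenzaldehyde
Conditions: BnBr (1.3 equiv), K2CO3 (2 equiv), DMF, 60 °C
Reagents that add atoms: benzyl bromide, BrCc1ccccc1
Why: Williamson ether synthesis under more forcing conditions, which the remaining chelated phenol needs; no other nucleophilic site is left.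

Step 4
Reactants: 5 2-(benzyloxy)-4-methoxy-6-propylbenzaldehyde
Product: 6 2-(benzyloxy)-4-methoxy-6-propylbenzoic acid
Conditions: NaClO2, NaH2PO4, 2-methylbut-2-ene (excess), t-BuOH/H2O, rt
Reagents that add atoms: sodium chlorite, [Na+].[O-]Cl=O
Why: Pinnick oxidation; the alkene scavenger removes the hypochlorous acid formed and so protects the electron-rich ring from chlorination, and the benzyl and methyl ethers are inert.

Step 5
Reactants: 6 2-(benzyloxy)-4-methoxy-6-propylbenzoic acid
Product: 7 2-(benzyloxy)-4-methoxy-6-propylbenzoyl chloride
Conditions: (COCl)2 (1.5 equiv), DMF (cat.), CH2Cl2, 0 °C to rt; evaporate, use crude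
Reagents that add atoms: oxalyl chloride, ClC(=O)C(=O)Cl
Why: Acid chloride formation by the DMF-catalysed oxalyl chloride method; the conditions are mild, all by-products are gases, and the hindered chloride can be used without purification.

Step 6
Reactants: 8 5,5-dimethylcyclohexane-1,3-dione (dimedone)
Product: 9 3-(benzyloxy)-5,5-dimethylcyclohex-2-en-1-one
Conditions: BnOH (1.2 equiv), TsOH·H2O (cat.), toluene, reflux, Dean–Stark trap
Reagents that add atoms: benzyl alcohol, OCc1ccccc1
Why: Acid-catalysed enol etherification of a cyclic 1,3-diketone (vinylogous ester formation) driven by azeotropic removal of water; the two carbonyls of 8 are equivalent, so a single product is expected.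

Step 7
Reactants: 9 3-(benzyloxy)-5,5-dimethylcyclohex-2-en-1-one; 7 2-(benzyloxy)-4-methoxy-6-propylbenzoyl chloride
Product: 11 5-(benzyloxy)-3,3-dimethylcyclohexa-1,5-dien-1-yl 2-(benzyloxy)-4-methoxy-6-propylbenzoate, via lithium dienolate 10 (not isolated)
Conditions: LiN(iPr)2 (1.05 equiv), THF, −78 °C; DMPU (2 equiv); then 7, −78 to −40 °C; cold NaHCO3 (aq) quench; Et3N-deactivated silica
Reagents that add atoms: none
Why: Kinetic deprotonation of a vinylogous ester at the CH2 between the carbonyl and the quaternary carbon (the enolate of the Stork–Danheiser alkylation) gives cross-conjugated dienolate 10; the doubly ortho-substituted aroyl chloride, the neopentyl carbon terminus of 10 and the dipolar cosolvent should all direct acylation to oxygen, giving the enol ester.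

Step 8
Reactants: 12 hept-1-yne
Product: 14 benzyl oct-2-ynoate, via lithium heptynide 13 (not isolated)
Conditions: n-BuLi (1.0 equiv), THF, −78 °C; then cannulate into ClCO2Bn (1.2 equiv), THF, −78 to 0 °C
Reagents that add atoms: benzyl chloroformate, O=C(Cl)OCc1ccccc1
Why: Deprotonation of a terminal alkyne and acylation of the lithium acetylide with a chloroformate; inverse addition at low temperature keeps the chloroformate in excess, so a second addition to the ynoate should not occur.

Step 9
Reactants: 11 5-(benzyloxy)-3,3-dimethylcyclohexa-1,5-dien-1-yl 2-(benzyloxy)-4-methoxy-6-propylbenzoate; 14 benzyl oct-2-ynoate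
Product: 16 benzyl 2-(benzyloxy)-4-{[2-(benzyloxy)-4-methoxy-6-propylbenzoyl]oxy}-6-pentylbenzoate, via bicyclo[2.2.2]octadiene adduct 15 (not isolated)
Conditions: 14 (3 equiv), mesitylene (2 M), 2,6-di-tert-butyl-4-methylpyridine (5 mol %), sealed tube, Ar, 165 °C
Reagents that add atoms: none
Why: A thermal, concerted [4+2] cycloaddition between the electron-rich diene 11 and the electron-poor alkyne 14 should give the bicyclo[2.2.2]octa-2,5-diene 15, whose CH2–C(CH3)2 bridge then leaves as 2-methylpropene in a retro-[4+2] step driven by aromatization (Alder–Rickert reaction). The closest known reaction type is the Alder–Rickert benzannulation of dimedone-derived 1,3-bis(silyloxy)cyclohexa-1,3-dienes and of 1-alkoxycyclohexa-1,3-dienes with acetylenic esters, which gives resorcylates and salicylates; 11 should be at least as reactive as a 1-alkoxycyclohexa-1,3-diene and less reactive than the bis(silyloxy) diene, because acyloxy is the weaker donor. Ring B is closed as a six-membered carbocycle by an intermolecular cycloaddition that forms C1–C2 and C5–C6 in one suprafacial event, and it becomes aromatic by cycloreversion, not by cyclization of a chain. No stereocenter is created in 16, since the two bridgehead centres of racemic 15 are lost with the bridge. The selectivity needed is regiochemical: the benzyloxy group on one diene terminus and the aroyloxy group on the internal carbon next to the other terminus both raise the HOMO coefficient at the unsubstituted CH terminus, which therefore bonds to the pentyl-bearing β-carbon of 14, where the LUMO coefficient is largest. The benzyloxy-bearing terminus then bonds to the ester-bearing α-carbon, which places the benzyl ether ortho and the depside oxygen para to the carboxyl. The medium is neutral and buffered against acid traces, so the enol ester, the later aryl ester, the benzyl ethers and the benzyl ester should survive. The temperature is held well below the range in which [1,5]-hydrogen shifts of cyclohexadienes would exchange the roles of the two oxygenated carbons.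

Step 10
Reactants: 16 benzyl 2-(benzyloxy)-4-{[2-(benzyloxy)-4-methoxy-6-propylbenzoyl]oxy}-6-pentylbenzoate
Product: 17 stenosporic acid, 4-[(2-hydroxy-4-methoxy-6-propylbenzoyl)oxy]-2-hydroxy-6-pentylbenzoic acid
Conditions: H2 (1 atm), 10% Pd/C, EtOAc, rt; filter, evaporate below 30 °C
Reagents that add atoms: none
Why: Catalytic hydrogenolysis should cleave both aryl benzyl ethers and the benzyl ester in one operation, while the aryl ester, the methyl ether and the arene rings are inert; the neutral, cold work-up avoids decarboxylation of the salicylic acid and transesterification of the depside.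

## Compound list

1 | 5-propylbenzene-1,3-diol (divarinol) | CCCc1cc(O)cc(O)c1 | starting material
2 | [(2,4-dihydroxy-6-propylphenyl)methylidene]dimethyliminium chloride | CCCc1cc(O)cc(O)c1C=[N+](C)C.[Cl-] | intermediate
3 | 2,4-dihydroxy-6-propylbenzaldehyde | CCCc1cc(O)cc(O)c1C=O | intermediate
4 | 2-hydroxy-4-methoxy-6-propylbenzaldehyde | CCCc1cc(OC)cc(O)c1C=O | intermediate
5 | 2-(benzyloxy)-4-methoxy-6-propylbenzaldehyde | CCCc1cc(OC)cc(OCc2ccccc2)c1C=O | intermediate
6 | 2-(benzyloxy)-4-methoxy-6-propylbenzoic acid | CCCc1cc(OC)cc(OCc2ccccc2)c1C(=O)O | intermediate
7 | 2-(benzyloxy)-4-methoxy-6-propylbenzoyl chloride | CCCc1cc(OC)cc(OCc2ccccc2)c1C(=O)Cl | intermediate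
8 | 5,5-dimethylcyclohexane-1,3-dione (dimedone) | CC1(C)CC(=O)CC(=O)C1 | starting material
9 | 3-(benzyloxy)-5,5-dimethylcyclohex-2-en-1-one | CC1(C)CC(=O)C=C(OCc2ccccc2)C1 | intermediate
10 | lithium 5-(benzyloxy)-3,3-dimethylcyclohexa-1,5-dien-1-olate | [Li+].[O-]C1=CC(C)(C)CC(OCc2ccccc2)=C1 | intermediate
11 | 5-(benzyloxy)-3,3-dimethylcyclohexa-1,5-dien-1-yl 2-(benzyloxy)-4-methoxy-6-propylbenzoate | CCCc1cc(OC)cc(OCc2ccccc2)c1C(=O)OC1=CC(C)(C)CC(OCc2ccccc2)=C1 | intermediate
12 | hept-1-yne | CCCCCC#C | starting material
13 | lithium hept-1-yn-1-ide | [Li+].[C-]#CCCCCC | intermediate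
14 | benzyl oct-2-ynoate | CCCCCC#CC(=O)OCc1ccccc1 | intermediate
15 | benzyl 1-(benzyloxy)-5-{[2-(benzyloxy)-4-methoxy-6-propylbenzoyl]oxy}-8,8-dimethyl-3-pentylbicyclo[2.2.2]octa-2,5-diene-2-carboxylate (racemic; the two bridgeheads are tied to each other by the bicycle) | CCCCCC1=C(C(=O)OCc2ccccc2)C2(OCc3ccccc3)CC(C)(C)C1C(OC(=O)c4c(OCc5ccccc5)cc(OC)cc4CCC)=C2 | intermediate
16 | benzyl 2-(benzyloxy)-4-{[2-(benzyloxy)-4-methoxy-6-propylbenzoyl]oxy}-6-pentylbenzoate | CCCCCc1cc(OC(=O)c2c(OCc3ccccc3)cc(OC)cc2CCC)cc(OCc2ccccc2)c1C(=O)OCc1ccccc1 | intermediate
17 | stenosporic acid, 4-[(2-hydroxy-4-methoxy-6-propylbenzoyl)oxy]-2-hydroxy-6-pentylbenzoic acid | CCCCCc1cc(OC(=O)c2c(O)cc(OC)cc2CCC)cc(O)c1C(=O)O | target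

## Step count and risks

Total step count: 10. Longest linear sequence: 8 steps (steps 1, 2, 3, 4, 5, 7, 9 and 10, from 1 to 17). Steps 6 and 8 are single-step branches.

**Step 9 (key step).** The cycloaddition may be too slow, because an acyloxy group is a weak donor and the alkyne carries a β-alkyl group. Prolonged heating could then lead to decomposition of the dienol ether or oligomerization of the ynoate before conversion. Acid traces, or hydrogen migration around the ring at higher temperature, could isomerize the diene. That would exchange the positions of the two oxygen substituents and give the benzoate with the depside oxygen ortho to the carboxyl.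
Fallback: the fallback sets out from dimedone 8 and ynoate 14, uses acid chloride 7, and returns to the route at 17. Ring B would be made with the symmetrical, more electron-rich diene, and the depside ester would be formed afterwards.
- Dimedone 8 would be O-silylated (Me3SiCl, Et3N) to 5,5-dimethyl-3-[(trimethylsilyl)oxy]cyclohex-2-en-1-one F1.
- F1 would be deprotonated with LiN(iPr)2 and silylated again to [(5,5-dimethylcyclohexa-1,3-diene-1,3-diyl)bis(oxy)]bis(trimethylsilane) F2.
- Heating F2 with 14 should give the adduct benzyl 8,8-dimethyl-3-pentyl-1,5-bis[(trimethylsilyl)oxy]bicyclo[2.2.2]octa-2,5-diene-2-carboxylate F3, which loses 2-methylpropene to give benzyl 6-pentyl-2,4-bis[(trimethylsilyl)oxy]benzoate F4.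
- Dilute aqueous HCl in THF would free benzyl 2,4-dihydroxy-6-pentylbenzoate F5.
- Acylation with 7 (Et3N, 4-(dimethylamino)pyridine cat., CH2Cl2, 0 °C) should take the unchelated 4-hydroxyl and give benzyl 4-{[2-(benzyloxy)-4-methoxy-6-propylbenzoyl]oxy}-2-hydroxy-6-pentylbenzoate F6.
- Hydrogenolysis of F6 as in step 10 gives 17.

The price is that the two ring B hydroxyls must then be told apart by chelation alone.

**Step 7.** Acylation of the dienolate on carbon instead of oxygen, equilibration of the enolate towards the extended isomer while the hindered chloride reacts slowly, or cleavage of the product enol ester by excess amide base would all lower the supply of 11.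
Fallback: it sets out from 9 and 6 and returns at 11. The enolate would be trapped on oxygen with silicon, where O-selectivity is not in doubt, and the acyl group would then be exchanged for silicon. LiN(iPr)2 and Me3SiCl would convert 9 into {[5-(benzyloxy)-3,3-dimethylcyclohexa-1,5-dien-1-yl]oxy}trimethylsilane F7. Cyanuric fluoride and pyridine would convert acid 6 into 2-(benzyloxy)-4-methoxy-6-propylbenzoyl fluoride F8. F7 and F8 with catalytic Bu4N[Ph3SiF2] in THF should give 11 by fluoride-catalysed O-acylation of the silyl enol ether, with loss of fluorotrimethylsilane.

**Step 2.** Over-alkylation to the dimethyl ether, or partial methylation of the chelated hydroxyl, would consume 3 and complicate separation.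
Fallback: it sets out from 3 and returns at 4. Both hydroxyls would be methylated on purpose (excess MeI, K2CO3, acetone, reflux) to give 2,4-dimethoxy-6-propylbenzaldehyde F9. BCl3 in CH2Cl2 at −78 to 0 °C would then cleave only the methyl ether ortho to the formyl group, by chelation, to give 4.

**Step 10.** Hydrogenolysis of the two benzyl ethers flanked by carbonyl groups may stall after the benzyl ester has gone, leaving partly protected material. Long exposure or warming during isolation could start decarboxylation of the product.
Fallback: it sets out from 16 and returns at 17. The benzyl groups would be removed without hydrogen by BCl3 with pentamethylbenzene as cation scavenger in CH2Cl2 at −78 °C, which should cleave benzyl ethers and the benzyl ester while the methyl ether para to the ring A carbonyl and the aryl ester stay. No new isolated compound is made.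

## Further compounds

F1 | step 9 | 5,5-dimethyl-3-[(trimethylsilyl)oxy]cyclohex-2-en-1-one | CC1(C)CC(=O)C=C(O[Si](C)(C)C)C1
F2 | step 9 | [(5,5-dimethylcyclohexa-1,3-diene-1,3-diyl)bis(oxy)]bis(trimethylsilane) | C[Si](C)(C)OC1=CC(O[Si](C)(C)C)=CC(C)(C)C1
F3 | step 9 | benzyl 8,8-dimethyl-3-pentyl-1,5-bis[(trimethylsilyl)oxy]bicyclo[2.2.2]octa-2,5-diene-2-carboxylate (racemic) | CCCCCC1=C(C(=O)OCc2ccccc2)C2(O[Si](C)(C)C)CC(C)(C)C1C(O[Si](C)(C)C)=C2
F4 | step 9 | benzyl 6-pentyl-2,4-bis[(trimethylsilyl)oxy]benzoate | CCCCCc1cc(O[Si](C)(C)C)cc(O[Si](C)(C)C)c1C(=O)OCc1ccccc1
F5 | step 9 | benzyl 2,4-dihydroxy-6-pentylbenzoate | CCCCCc1cc(O)cc(O)c1C(=O)OCc1ccccc1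
F6 | step 9 | benzyl 4-{[2-(benzyloxy)-4-methoxy-6-propylbenzoyl]oxy}-2-hydroxy-6-pentylbenzoate | CCCCCc1cc(OC(=O)c2c(OCc3ccccc3)cc(OC)cc2CCC)cc(O)c1C(=O)OCc1ccccc1
F7 | step 7 | {[5-(benzyloxy)-3,3-dimethylcyclohexa-1,5-dien-1-yl]oxy}trimethylsilane | C[Si](C)(C)OC1=CC(C)(C)CC(OCc2ccccc2)=C1
F8 | step 7 | 2-(benzyloxy)-4-methoxy-6-propylbenzoyl fluoride | CCCc1cc(OC)cc(OCc2ccccc2)c1C(=O)F
F9 | step 2 | 2,4-dimethoxy-6-propylbenzaldehyde | CCCc1cc(OC)cc(OC)c1C=O
F0 | step 10 | none | none
A1 | alternative 1 | benzyl 4-[(2,4-dihydroxy-6-propylbenzoyl)oxy]-2-hydroxy-6-pentylbenzoate | CCCCCc1cc(OC(=O)c2c(O)cc(O)cc2CCC)cc(O)c1C(=O)OCc1ccccc1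
A2 | alternative 1 | benzyl 2-hydroxy-6-pentyl-4-[(3,5,7-trioxodecanoyl)oxy]benzoate | CCCCCc1cc(OC(=O)CC(=O)CC(=O)CC(=O)CCC)cc(O)c1C(=O)OCc1ccccc1
A3 | alternative 2 | benzyl 4-[(2,4-dimethoxy-6-propylbenzoyl)oxy]-2-methoxy-6-pentylbenzoate | CCCCCc1cc(OC(=O)c2c(OC)cc(OC)cc2CCC)cc(OC)c1C(=O)OCc1ccccc1
A4 | alternative 2 | 2-oxo-6-pentyl-2H-pyran-4-yl 2,4-dimethoxy-6-propylbenzoate | CCCCCc1cc(OC(=O)c2c(OC)cc(OC)cc2CCC)cc(=O)o1
A5 | alternative 2 | benzyl 3-methoxyprop-2-ynoate | COC#CC(=O)OCc1ccccc1
A6 | alternative 3 | benzyl 2-hydroxy-4-[(2-hydroxy-4-methoxy-6-propylbenzoyl)oxy]-6-pentylbenzoate | CCCCCc1cc(OC(=O)c2c(O)cc(OC)cc2CCC)cc(O)c1C(=O)OCc1ccccc1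
A7 | alternative 3 | benzyl 4-(hex-2-ynoyloxy)-2-hydroxy-6-pentylbenzoate | CCCCCc1cc(OC(=O)C#CCCC)cc(O)c1C(=O)OCc1ccccc1
A8 | alternative 3 | [(1,3-dimethoxybuta-1,3-dien-1-yl)oxy]trimethylsilane | COC(=C)C=C(OC)O[Si](C)(C)C
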